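**Retrosynthetic overview**
1. Target 23 comes from the 9‑alcohol 22 by acetylation. The cyclobutane is the last ring: the C4–C10 bond is closed by an epoxide‑triggered cation–olefin cyclisation of the himachalane‑type 9,10‑epoxide 19 through its silyl dienol ether (the himachalyl → longipinyl cation step); the epoxide delivers the C9 oxygen and fixes C9 and C10.
2. The six‑membered ring of the himachalane bicycle 13 is closed before that, by anionic 6π‑electrocyclisation of the divinyl ketone 10 (C4–C5 bond) and kinetic protonation (cis ring fusion).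
3. 10 comes from the hydroxy enone 6 (Shapiro vinyllithium) and Weinreb amide 8; 6 comes from eucarvone 4 (asymmetric γ,δ‑epoxidation, hydrogenolysis), and 4 from carvone 1.
4. The C7 carbinol relays chirality to C5/C11, is then reset by oxidation/reduction and esterified with angelic acid 16 before the epoxidation.
5. Ring order: seven‑membered ring, then six‑membered ring (ring A), then four‑membered ring.

Assumption: 8 and 16 are bought; the catalyst enantiomer in step 2 is assigned by analogy with 2,2‑dimethylchromenes.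

Skeleton numbering used for all intermediates: C1 (C=O), C2=C3(CH3), C4, C5, C6(CH3)2, C7 (O‑angelate), C8, C9 (OAc), C10(CH3), C11. Ring A is C1–C2–C3–C4–C5–C11, the seven‑membered ring is C5–C6–C7–C8–C9–C10–C11, the cyclobutane is C4–C5–C11–C10.

**Route**

Step 1
Reactants: 1 (R)-(−)-carvone
Product: 4 eucarvone (2,6,6-trimethylcyclohepta-2,4-dien-1-one), via carvone hydrobromide 2 (not isolated), via car-3-en-2-one 3 (not isolated)
Conditions: HBr (33% in AcOH), 0 °C; evaporate; KOH, MeOH, 0 °C to reflux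
Reagents that add atoms: none
Why: Markovnikov HBr addition to the isopropenyl group, 3‑exo‑tet enolate alkylation to the carenone and electrocyclic opening of its dienolate (norcaradiene–cycloheptatriene valence isomerisation) give achiral eucarvone (classic carvone → eucarvone conversion; either carvone enantiomer serves).

Step 2
Reactants: 4 eucarvone
Product: 5 (1S,7R)-3,6,6-trimethyl-8-oxabicyclo[5.1.0]oct-2-en-4-one
Conditions: (S,S)-(salen)MnCl [(S,S)-N,N′-bis(3,5-di-tert-butylsalicylidene)-1,2-cyclohexanediaminomanganese chloride, trivalent manganese] (5 mol%), NaOCl (aq., pH 11.3), 4-phenylpyridine N-oxide (20 mol%), CH2Cl2, 0 °C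
Reagents that add atoms: sodium hypochlorite, [Na+].[O-]Cl
Why: Jacobsen–Katsuki epoxidation; the electrophilic oxo‑manganese species takes the electron‑richer cis‑disubstituted γ,δ‑alkene flanked by CMe2 (the 2,2‑dimethylchromene substrate type), and the catalyst decides the face, setting the future C7.

Step 3
Reactants: 5 epoxy enone
Product: 6 (5S)-5-hydroxy-2,6,6-trimethylcyclohept-2-en-1-one
Conditions: Pd2(dba)3·CHCl3 (2.5 mol%), PBu3 (10 mol%), HCO2H, Et3N, 1,4-dioxane, rt; then DBU (0.1 equiv), rt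
Reagents that add atoms: none
Why: Tsuji‑type hydrogenolysis of an alkenyl oxirane; zerovalent palladium ionises the allylic C8–O bond and formate delivers hydride to the π‑allyl, the C7–O bond is untouched (configuration retained), and DBU brings any β,γ‑isomer into conjugation.

Step 4
Reactants: 6 hydroxy enone
Product: 7 N′-[(1E,5S)-5-hydroxy-2,6,6-trimethylcyclohept-2-en-1-ylidene]-2,4,6-tri(propan-2-yl)benzenesulfonohydrazide
Conditions: 2,4,6-(i-Pr)3C6H2SO2NHNH2 (1.05 equiv), HCl (cat.), THF, rt
Reagents that add atoms: 2,4,6-tri(propan-2-yl)benzenesulfonohydrazide, CC(C)c1cc(C(C)C)c(S(=O)(=O)NN)c(C(C)C)c1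
Why: acid‑catalysed hydrazone condensation, with the sulfonamide anti to the substituted alkene carbon and therefore syn to the C5 methylene that has to be deprotonated next.

Step 5
Reactants: 7 hydrazone; 8 N-methoxy-N,3-dimethylbut-2-enamide
Product: 10 1-[(4S)-4-hydroxy-3,3,7-trimethylcyclohepta-1,6-dien-1-yl]-3-methylbut-2-en-1-one, via dienyllithium alkoxide 9 (not isolated)
Conditions: n-BuLi (3.2 equiv), THF, −78 to 0 °C; then 8, −78 to 0 °C; aq. NH4Cl
Reagents that add atoms: none
Why: Shapiro reaction (deprotonation at C5, loss of sulfinate and N2) gives the 2‑lithio‑1,3‑diene, which the Weinreb amide acylates once because the chelated tetrahedral adduct survives until work‑up; the lithium alkoxide at C7 is a spectator.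

Step 6
Reactants: 10 divinyl ketone
Product: 13 (4aS,6S,9aR)-6-hydroxy-3,5,5,9-tetramethyl-4,4a,5,6,7,9a-hexahydro-1H-benzo[7]annulen-1-one, via dipotassium trienolate 11 (not isolated), via dipotassium dienolate 12 (not isolated)
Conditions: KN(SiMe3)2 (2.3 equiv), THF, −78 to 0 °C; then AcOH, −78 °C
Reagents that add atoms: none
Why: γ‑deprotonation gives a 2‑oxidohexatriene that closes by anion‑accelerated disrotatory 6π‑electrocyclisation (the phorone → isophorone cyclisation); C4 bonds to C5 on the face away from the pseudoaxial C6 methyl with the C7 oxygen pseudoequatorial (C4 trans to O‑7), and kinetic α‑protonation at C11 anti to the quaternary C6 gives the cis ring fusion and leaves the 9,10‑alkene unconjugated.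

Step 7
Reactants: 13 hydroxy dienone
Product: 14 (4aS,9aR)-3,5,5,9-tetramethyl-4a,5,7,9a-tetrahydro-1H-benzo[7]annulene-1,6(4H)-dione
Conditions: Dess–Martin periodinane, pyridine, CH2Cl2, 0 °C
Reagents that add atoms: none
Why: Dess–Martin oxidation under buffered, non‑enolising conditions removes the relay stereocentre at C7 without moving the skipped alkene.

Step 8
Reactants: 14 dione
Product: 15 (4aS,6R,9aR)-6-hydroxy-3,5,5,9-tetramethyl-4,4a,5,6,7,9a-hexahydro-1H-benzo[7]annulen-1-one
Conditions: NaBH4, MeOH/CH2Cl2 (1:1), −78 °C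
Reagents that add atoms: none
Why: chemoselective borohydride reduction of the saturated ketone beside the hindered conjugated enone; hydride enters axially from the convex face of the cis‑fused bicycle and gives the equatorial 7‑alcohol cis to C4 (7R).

Step 9
Reactants: 15 alcohol; 16 angelic acid
Product: 18 (4aS,6R,9aR)-3,5,5,9-tetramethyl-1-oxo-4,4a,5,6,7,9a-hexahydro-1H-benzo[7]annulen-6-yl (2Z)-2-methylbut-2-enoate, via mixed anhydride 17 (not isolated)
Conditions: 16, 2,4,6-Cl3C6H2COCl, Et3N, toluene, rt; then 15, toluene, 80 °C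
Reagents that add atoms: none
Why: Yamaguchi‑type mixed‑anhydride esterification, the standard way to angeloylate hindered alcohols without Z → E isomerisation; H‑11 lies in the plane of both neighbouring π systems and is not removed by the amine.

Step 10
Reactants: 18 angelate
Product: 19 (4aS,6R,8R,9S,9aR)-8,9-epoxy-3,5,5,9-tetramethyl-1-oxo-4,4a,5,6,7,8,9,9a-octahydro-1H-benzo[7]annulen-6-yl (2Z)-2-methylbut-2-enoate
Conditions: mCPBA (1.05 equiv), CH2Cl2, 0 °C
Reagents that add atoms: mCPBA (3-chloroperoxybenzoic acid), OOC(=O)c1cccc(Cl)c1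
Why: Prilezhaev epoxidation of the only electron‑rich alkene (enone and angelate C=C are deactivated); the peracid attacks C9=C10 anti to the pseudoaxial C11–C1 bond (convex face), placing the oxygen on the side of H‑5/H‑11 (9R,10S in skeleton numbering).

Step 11
Reactants: 19 epoxy enone
Product: 22 (4R,5S,7R,9R,10R,11R)-9-hydroxy-1-oxolongipin-2-en-7-yl (2Z)-2-methylbut-2-enoate, via silyl dienol ether 20 (not isolated), via trimethylsilyl ether 21 (not isolated)
Conditions: LiN(SiMe3)2 (1.2 equiv), Me3SiCl, THF, −78 °C; solvent exchange to CH2Cl2; Me3SiOTf (0.2 equiv), 2,6-di-tert-butyl-4-methylpyridine (0.3 equiv), −78 to −40 °C; then aq. citric acid, THF, 0 °C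
Reagents that add atoms: none
Why: Proposed new method: in the cis‑fused bicycle C6 is equatorial and C10 axial on ring A, so H‑11 is equatorial and stereoelectronically non‑acidic and the amide base removes the axial H‑4 to give the linear 1‑silyloxy‑1,3‑diene; on silyl triflate activation of the epoxide the axial π‑lobe at C4, 1,3‑diaxial to C10, attacks the tertiary C10 anti to the departing oxygen (4‑exo, inversion at C10, C9–O retained as 9R), and epoxide strain release plus irreversible silyl transfer from the oxocarbenium ion pay for the cyclobutane; this sets C4 and C10 and is the laboratory counterpart of the himachalyl → longipinyl cation closure, the closest known reactions being epoxide‑initiated cation–olefin cyclisations terminated by silyl enol ethers and the four‑ring‑closing step of Lewis‑acid Michael–aldol [2+2] reactions of silyl enol ethers.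

Step 12
Reactants: 22 hydroxy tricycle
Product: 23 (4R,5S,7R,9R,10R,11R)-9-acetoxy-1-oxolongipin-2-en-7-yl (2Z)-2-methylbut-2-enoate (CNP0260482.1)
Conditions: Ac2O, DMAP (cat.), pyridine, CH2Cl2, rt
Reagents that add atoms: acetic anhydride, CC(=O)OC(C)=O
Why: DMAP‑catalysed acetylation of the only free hydroxyl; no stereocentre is touched.

**Compound list**
1 | (R)-(−)-carvone, (5R)-2-methyl-5-(prop-1-en-2-yl)cyclohex-2-en-1-one | CC1=CC[C@H](CC1=O)C(C)=C | starting material
2 | carvone hydrobromide, (5R)-5-(2-bromopropan-2-yl)-2-methylcyclohex-2-en-1-one | CC1=CC[C@H](CC1=O)C(C)(C)Br | intermediate (not isolated)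
3 | car-3-en-2-one, (1S,6R)-3,7,7-trimethylbicyclo[4.1.0]hept-3-en-2-one | CC1=CC[C@@H]2[C@H](C1=O)C2(C)C | intermediate (not isolated)
4 | eucarvone, 2,6,6-trimethylcyclohepta-2,4-dien-1-one | CC1=CC=CC(C)(C)CC1=O | intermediate
5 | (1S,7R)-3,6,6-trimethyl-8-oxabicyclo[5.1.0]oct-2-en-4-one | O1[C@H]2[C@@H]1C=C(C)C(=O)CC2(C)C | intermediate
6 | (5S)-5-hydroxy-2,6,6-trimethylcyclohept-2-en-1-one | O[C@H]1CC=C(C)C(=O)CC1(C)C | intermediate
7 | N′-[(1E,5S)-5-hydroxy-2,6,6-trimethylcyclohept-2-en-1-ylidene]-2,4,6-tri(propan-2-yl)benzenesulfonohydrazide | O[C@H]1CC=C(C)/C(CC1(C)C)=N/NS(=O)(=O)c1c(C(C)C)cc(C(C)C)cc1C(C)C | intermediate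
8 | N-methoxy-N,3-dimethylbut-2-enamide | CC(C)=CC(=O)N(C)OC | starting material
9 | lithium (1S)-4-lithio-2,2,5-trimethylcyclohepta-3,5-dien-1-olate | [Li]O[C@H]1CC=C(C)C([Li])=CC1(C)C | intermediate (not isolated)
10 | 1-[(4S)-4-hydroxy-3,3,7-trimethylcyclohepta-1,6-dien-1-yl]-3-methylbut-2-en-1-one | O[C@H]1CC=C(C)C(C(=O)C=C(C)C)=CC1(C)C | intermediate
11 | dipotassium trienolate of 10 (alkoxide at C7, 2-oxidohexatriene C4=C3–C2=C1(OK)–C11=C5) | [K]O[C@H]1CC=C(C)C(/C(O[K])=C\C(C)=C)=CC1(C)C | intermediate (not isolated)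
12 | ring-closed dipotassium dienolate (C4–C5 bond formed, enolate C1=C11, alkoxide at C7) | [K]O[C@H]1CC=C(C)C2=C(O[K])C=C(C)C[C@@H]2C1(C)C | intermediate (not isolated)
13 | (4aS,6S,9aR)-6-hydroxy-3,5,5,9-tetramethyl-4,4a,5,6,7,9a-hexahydro-1H-benzo[7]annulen-1-one | O[C@H]1CC=C(C)[C@@H]2C(=O)C=C(C)C[C@@H]2C1(C)C | intermediate
14 | (4aS,9aR)-3,5,5,9-tetramethyl-4a,5,7,9a-tetrahydro-1H-benzo[7]annulene-1,6(4H)-dione | O=C1CC=C(C)[C@@H]2C(=O)C=C(C)C[C@@H]2C1(C)C | intermediate
15 | (4aS,6R,9aR)-6-hydroxy-3,5,5,9-tetramethyl-4,4a,5,6,7,9a-hexahydro-1H-benzo[7]annulen-1-one | O[C@@H]1CC=C(C)[C@@H]2C(=O)C=C(C)C[C@@H]2C1(C)C | intermediate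
16 | angelic acid, (2Z)-2-methylbut-2-enoic acid | C/C=C(/C)C(=O)O | starting material
17 | (2Z)-2-methylbut-2-enoic 2,4,6-trichlorobenzoic anhydride | C/C=C(/C)C(=O)OC(=O)c1c(Cl)cc(Cl)cc1Cl | intermediate (not isolated)
18 | (4aS,6R,9aR)-3,5,5,9-tetramethyl-1-oxo-4,4a,5,6,7,9a-hexahydro-1H-benzo[7]annulen-6-yl (2Z)-2-methylbut-2-enoate | C/C=C(/C)C(=O)O[C@@H]1CC=C(C)[C@@H]2C(=O)C=C(C)C[C@@H]2C1(C)C | intermediate
19 | (4aS,6R,8R,9S,9aR)-8,9-epoxy-3,5,5,9-tetramethyl-1-oxo-4,4a,5,6,7,8,9,9a-octahydro-1H-benzo[7]annulen-6-yl (2Z)-2-methylbut-2-enoate (9,10-epoxide, oxygen on the face of H-5/H-11) | C/C=C(/C)C(=O)O[C@@H]1C[C@H]2O[C@@]2(C)[C@@H]3C(=O)C=C(C)C[C@@H]3C1(C)C | intermediate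
20 | trimethylsilyl dienol ether of 19 (ring A: C1(OSiMe3)=C2–C3(CH3)=C4) | C/C=C(/C)C(=O)O[C@@H]1C[C@H]2O[C@@]2(C)[C@@H]3C(O[Si](C)(C)C)=CC(C)=C[C@@H]3C1(C)C | intermediate (not isolated)
21 | 9-O-trimethylsilyl ether of 22 | C/C=C(/C)C(=O)O[C@@H]1C[C@@H](O[Si](C)(C)C)[C@@]2(C)[C@@H]3C(=O)C=C(C)[C@H]2[C@@H]3C1(C)C | intermediate (not isolated)
22 | (4R,5S,7R,9R,10R,11R)-9-hydroxy-1-oxolongipin-2-en-7-yl (2Z)-2-methylbut-2-enoate | C/C=C(/C)C(=O)O[C@@H]1C[C@@H](O)[C@@]2(C)[C@@H]3C(=O)C=C(C)[C@H]2[C@@H]3C1(C)C | intermediate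
23 | (4R,5S,7R,9R,10R,11R)-9-acetoxy-1-oxolongipin-2-en-7-yl (2Z)-2-methylbut-2-enoate, CNP0260482.1 | C/C=C(/C)C(=O)O[C@@H]1C[C@@H](OC(C)=O)[C@@]2(C)[C@@H]3C(=O)C=C(C)[C@H]2[C@@H]3C1(C)C | target

**Count**
Total steps: 12. Longest linear sequence: 12 (from 1; 8 and 16 are bought).

**Steps most likely to fail**

Step 11 (cyclobutane closure). The activated epoxide can lose a proton or suffer a 1,2‑hydride shift faster than the strained 4‑exo attack, and the exocyclic dienol ether isomer cannot cyclise. The fallback sets out from 18 and comes back at 23, replacing the epoxide by a neighbouring‑group‑stabilised electrophile that cannot rearrange and that carries the acetate. OsO4 (cat.)/N‑methylmorpholine N‑oxide dihydroxylates C9=C10 from the convex face to the 9,10‑cis‑diol F1. Trimethyl orthoacetate with pyridinium p‑toluenesulfonate gives the cyclic orthoacetate F2. LiN(SiMe3)2/Me3SiCl gives its silyl dienol ether F3. Me3SiOTf then ionises the orthoester to the 2‑methyl‑1,3‑dioxolan‑2‑ylium ion on the face of H‑5/H‑11, which C4 opens at C10 from the opposite face (Woodward–Prévost‑type acetoxonium opening with inversion). This gives 23 directly, so step 12 is not needed.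

Step 6 (ring A). The dienolate geometry, the level of 1,3‑induction from C7 and the face of protonation at C11 are all untested on this substrate. The fallback sets out from 7 and comes back at 13, building ring A stepwise (Michael/aldol) instead of by electrocyclisation. The Shapiro vinyllithium 9 is acylated with N‑methoxy‑N‑methylacetamide to the methyl ketone F4. A Mukaiyama–Michael addition of 2‑(trimethylsilyloxy)propene (TiCl4, CH2Cl2, −78 °C) at C5 gives the 1,5‑diketone F5. Aldol condensation (pyrrolidine, AcOH) of the acetyl methyl onto the less hindered side‑chain ketone closes ring A to 13.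

Step 2 (asymmetric epoxidation). An electron‑poor dienone may give low conversion or low enantiomeric excess. The fallback sets out from 4 and comes back at 6, moving the asymmetric event to a ketone reduction. mCPBA gives the racemic epoxide, that is 5 together with its enantiomer F6. Pd(PPh3)4 (zerovalent palladium) isomerises the alkenyl oxirane to the achiral 2,6,6‑trimethylcyclohept‑2‑ene‑1,5‑dione F7. A ketoreductase (NADPH, glucose/glucose dehydrogenase recycling) selected for the (S)‑alcohol reduces the saturated, α‑quaternary ketone to 6.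

**Further compounds**
F1 | step 11 | 9,10-cis-diol of 18, both hydroxyls on the face of H-5/H-11 | C/C=C(/C)C(=O)O[C@@H]1C[C@@H](O)[C@@](C)(O)[C@@H]2C(=O)C=C(C)C[C@@H]2C1(C)C
F2 | step 11 | cyclic orthoacetate of F1 (2-methoxy-2-methyl-1,3-dioxolane across C9/C10, both epimers at the orthoester carbon) | C/C=C(/C)C(=O)O[C@@H]1C[C@H]2OC(C)(OC)O[C@@]2(C)[C@@H]3C(=O)C=C(C)C[C@@H]3C1(C)C
F3 | step 11 | trimethylsilyl dienol ether of F2 | C/C=C(/C)C(=O)O[C@@H]1C[C@H]2OC(C)(OC)O[C@@]2(C)[C@@H]3C(O[Si](C)(C)C)=CC(C)=C[C@@H]3C1(C)C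
F4 | step 6 | 1-[(4S)-4-hydroxy-3,3,7-trimethylcyclohepta-1,6-dien-1-yl]ethan-1-one | O[C@H]1CC=C(C)C(C(C)=O)=CC1(C)C
F5 | step 6 | 1,5-diketone: C11 acetyl, C5 2-oxopropyl, C7 hydroxyl, 9,10-alkene | O[C@H]1CC=C(C)[C@H](C(C)=O)[C@H](CC(C)=O)C1(C)C
F6 | step 2 | (1R,7S)-3,6,6-trimethyl-8-oxabicyclo[5.1.0]oct-2-en-4-one | O1[C@@H]2[C@H]1C=C(C)C(=O)CC2(C)C
F7 | step 2 | 2,6,6-trimethylcyclohept-2-ene-1,5-dione | O=C1CC=C(C)C(=O)CC1(C)C
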